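**Plan**
- The retrosynthesis first cuts the thiophene–thiophene bond between the alpha carbon of ring A (the thiophene carrying the CH2O ester) and the alpha carbon of ring B (the thiophene carrying the alkyne). It then cuts the two ester C–O bonds and the ring B–alkyne bond.
- Forward, ring A is acylated to ester 3. Ring B is alkynylated at its iodide and the alcohol is acylated to bromide 8. The two finished halves are joined last, and both thiophene rings are bought, so no ring is built.
- The enabling feature is that C5 of ring A in 3 is its only CH next to sulfur. Ring B in 8 carries bromine on one alpha carbon and the alkyne on the other, so neither 8 nor the product has an alpha C–H left.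
- The target has no stereocentre, and the enoate has two identical methyl groups on its beta carbon, so no stereochemistry has to be set.

Key step: step 4

**Route**

Step 1
Reactants: 1 thiophen-2-ylmethanol; 2 3-methylbut-2-enoyl chloride
Product: 3 thiophen-2-ylmethyl 3-methylbut-2-enoate
Conditions: pyridine (2 equiv), CH2Cl2, 0 °C to rt
Reagents that add atoms: none
Why: Acylation of a primary alcohol by an acyl chloride (nucleophilic acyl substitution), in which the weak base pyridine takes up HCl without deprotonating the gamma methyl groups of 2 to a vinylketene, so the double bond should stay conjugated and the acid-sensitive thienylmethyl alcohol never meets free acid.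

Step 2
Reactants: 4 2-bromo-5-iodothiophene; 5 but-3-yn-1-ol
Product: 6 4-(5-bromothiophen-2-yl)but-3-yn-1-ol
Conditions: PdCl2(PPh3)2 (2 mol %), CuI (4 mol %), Et3N, THF, degassed, rt
Reagents that add atoms: none
Why: Sonogashira coupling, in which zerovalent palladium at room temperature inserts into the C–I bond far faster than into the C–Br bond, so the alkyne should enter only at the iodinated alpha carbon and the bromide is kept for step 4.

Step 3
Reactants: 6 4-(5-bromothiophen-2-yl)but-3-yn-1-ol; 7 3-methylbutanoyl chloride
Product: 8 4-(5-bromothiophen-2-yl)but-3-yn-1-yl 3-methylbutanoate
Conditions: Et3N, DMAP (cat.), CH2Cl2, 0 °C to rt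
Reagents that add atoms: none
Why: DMAP-catalysed acylation of the primary homopropargylic alcohol by an acyl chloride (nucleophilic acyl substitution), to which the aryl bromide and the internal alkyne are inert.

Step 4
Reactants: 3 thiophen-2-ylmethyl 3-methylbut-2-enoate (1.3 equiv); 8 4-(5-bromothiophen-2-yl)but-3-yn-1-yl 3-methylbutanoate
Product: 9 [5'-(4-(3-methylbutanoyloxy)but-1-yn-1-yl)-2,2'-bithiophen-5-yl]methyl 3-methylbut-2-enoate (CNP0114739.0)
Conditions: Pd(OAc)2 (5 mol %), PCy3·HBF4 (10 mol %), PivOH (30 mol %), K2CO3 (2 equiv), DMA, argon, 100 °C
Reagents that add atoms: none
Why: Direct C–H arylation by concerted metalation–deprotonation: zerovalent palladium formed in the flask inserts into the C–Br bond of 8, pivalate replaces bromide on the divalent arylpalladium and removes the C5 proton of 3 as the Pd–C bond forms, and reductive elimination gives the inter-ring bond and returns zerovalent palladium. The closest known reaction type is the pivalate-assisted direct arylation of 2-substituted thiophenes with heteroaryl bromides. No ring is closed and no stereocentre arises, so the step needs only regio- and chemoselectivity. Regioselectivity for C5 over C3 and C4 comes from the lower metalation barrier of the C–H next to sulfur, and C5 is the only such position in 3; because 8 and 9 have no alpha C–H, self-coupling of 8 through C–H and over-arylation of 9 are excluded. Chemoselectivity rests on oxidative addition into C–Br being much faster than into the thienylmethyl C–O bond, on the internal alkyne having no terminal C–H for Sonogashira or Glaser pathways, on the trisubstituted enoate being a poor Heck acceptor, and on both esters tolerating anhydrous carbonate and pivalate.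

**Compound list**

1 | thiophen-2-ylmethanol | OCc1cccs1 | starting material
2 | 3-methylbut-2-enoyl chloride | CC(C)=CC(=O)Cl | starting material
3 | thiophen-2-ylmethyl 3-methylbut-2-enoate | CC(C)=CC(=O)OCc1cccs1 | intermediate
4 | 2-bromo-5-iodothiophene | Brc1ccc(I)s1 | starting material
5 | but-3-yn-1-ol | C#CCCO | starting material
6 | 4-(5-bromothiophen-2-yl)but-3-yn-1-ol | OCCC#Cc1ccc(Br)s1 | intermediate
7 | 3-methylbutanoyl chloride | CC(C)CC(=O)Cl | starting material
8 | 4-(5-bromothiophen-2-yl)but-3-yn-1-yl 3-methylbutanoate | CC(C)CC(=O)OCCC#Cc1ccc(Br)s1 | intermediate
9 | [5'-(4-(3-methylbutanoyloxy)but-1-yn-1-yl)-2,2'-bithiophen-5-yl]methyl 3-methylbut-2-enoate (CNP0114739.0) | CC(C)=CC(=O)OCc1ccc(-c2ccc(C#CCCOC(=O)CC(C)C)s2)s1 | target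

**Count**

Total steps: 4. Longest linear sequence: 3 steps (steps 2, 3 and 4); step 1 runs in parallel.

**Steps most likely to fail**

1. Step 4. The arylpalladium intermediate may add across the alkyne of 8 or 9, zerovalent palladium may insert into the thienylmethyl C–O bond of 3, or the catalyst may die at 100 °C before conversion is complete. The fallback sets out from 3 and makes the same bond through a pre-formed boron partner. Iridium-catalysed C–H borylation of the same C5–H ([Ir(OMe)(cod)]2, 4,4'-di-tert-butyl-2,2'-bipyridine, bis(pinacolato)diboron, THF, rt to 50 °C) should give [5-(4,4,5,5-tetramethyl-1,3,2-dioxaborolan-2-yl)thiophen-2-yl]methyl 3-methylbut-2-enoate F1. Suzuki–Miyaura coupling of F1 with 8 (Pd(PPh3)4, K3PO4, THF/H2O, 60 °C) would then join the rings at a lower temperature and come back to the route at 9.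

2. Step 2. Site selectivity between iodide and bromide may erode and give double alkynylation, and the terminal alkyne may dimerise oxidatively if oxygen is not excluded. The fallback sets out from 5 and removes the competition between two halides. Sonogashira coupling of 5 with bought 2-iodothiophene (Ic1cccs1) under the same PdCl2(PPh3)2/CuI/Et3N conditions should give 4-(thiophen-2-yl)but-3-yn-1-ol F2. Electrophilic bromination of F2 at its free alpha carbon with N-bromosuccinimide (DMF, 0 °C, dark) comes back to the route at 6.

3. Step 1. Deprotonation of the acyl chloride at a gamma methyl group may form a vinylketene and move the double bond out of conjugation, or traces of acid may ionise the thienylmethyl alcohol and cause oligomerisation. The fallback sets out from 1 and activates the alcohol instead of the acyl group. Mitsunobu esterification with 3-methylbut-2-enoic acid (CC(C)=CC(=O)O), PPh3 and diisopropyl azodicarboxylate in THF at 0 °C to rt involves no acyl chloride, ketene or free strong acid. It comes back to the route directly at 3, so no new compound arises on the way (F0).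

**Further compounds**

F1 | step 4 | [5-(4,4,5,5-tetramethyl-1,3,2-dioxaborolan-2-yl)thiophen-2-yl]methyl 3-methylbut-2-enoate | CC(C)=CC(=O)OCc1ccc(B2OC(C)(C)C(C)(C)O2)s1
F2 | step 2 | 4-(thiophen-2-yl)but-3-yn-1-ol | OCCC#Cc1cccs1
F0 | step 1 | none | none
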